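**Retrosynthetic overview**
1. Enamide C–N bond: target 15 ⇒ α-iodoenone 14 + primary amide 7 (Cu-catalysed vinylic amidation, last step).
2. 14 ⇒ cis-diol enone 13 (α-iodination) ⇒ achiral p-quinol 10 by a desymmetrising syn-hydration: one C–O bond made, both ring stereocentres set (key step).
3. 10 ⇒ 5-(4-hydroxyphenyl)pentanoic acid 8 by oxidative dearomatisation; the only ring is bought as the arene, so no ring is constructed.
4. 7 ⇒ alcohol 5 (oxidation/Wittig) ⇒ 4-methylpent-1-ene 1 by two Zr-catalysed asymmetric carboaluminations (syn-4,6-dimethyl array).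

Assumption: 5-(4-hydroxyphenyl)pentanoic acid, both enantiomers of (NMI)2ZrCl2 and Ph3P=CHCONH2 (or its phosphonium chloride) are taken as catalogue items; the target SMILES is read as ring (1R,6S) cis-diol and side chain (2E,4S,6S) with syn methyls.

**Route**

Step 1
Reactants: 1 4-methylpent-1-ene
Product: 3 (4S)-4,6-dimethylhept-1-ene, via alane 2 (not isolated)
Conditions: Me3Al (2 equiv), (+)-(NMI)2ZrCl2 (4 mol%), MAO (10 mol%), CH2Cl2, 0 °C→rt; evaporate; Zn(OTf)2 (1 equiv, shuttle, not consumed), DMF, 70 °C; CH2=CHBr, Pd(DPEphos)Cl2 (3 mol%), DIBAL-H (6 mol%), THF–DMF, rt; aq. HCl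
Reagents that add atoms: trimethylaluminium C[Al](C)C; vinyl bromide C=CBr
Why: Zr-catalysed asymmetric carboalumination (ZACA) adds Me–Al across the terminal alkene with catalyst-controlled face selectivity (about 75–80% ee; the (+)-catalyst is the enantiomer that gives (S)-2-methylalkyl metals), and the primary alkyl metal is then vinylated by Pd-catalysed Negishi-type coupling without touching the new stereocentre.

Step 2
Reactants: 3 (4S)-4,6-dimethylhept-1-ene
Product: 5 (2S,4S)-2,4,6-trimethylheptan-1-ol, via alane 4 (not isolated)
Conditions: Me3Al (2 equiv), (+)-(NMI)2ZrCl2 (4 mol%), MAO (10 mol%), CH2Cl2, 0 °C→rt; O2, 0 °C→rt; aq. HCl; chromatography to remove the anti isomer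
Reagents that add atoms: trimethylaluminium C[Al](C)C; dioxygen O=O
Why: A second ZACA with the same catalyst enantiomer sets C2 syn to the existing methyl, O2 oxidises the C–Al bond with retention, and removing the minor anti diastereomer leaves the syn alcohol in about 97% ee by statistical amplification.

Step 3
Reactants: 5 (2S,4S)-2,4,6-trimethylheptan-1-ol
Product: 7 (2E,4S,6S)-4,6,8-trimethylnon-2-enamide, via aldehyde 6 (not isolated)
Conditions: IBX (1.2 equiv), DMSO, rt; then Ph3P=CHCONH2 (1.8 equiv), rt
Reagents that add atoms: (carbamoylmethylene)triphenylphosphorane NC(=O)C=P(c1ccccc1)(c1ccccc1)c1ccccc1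
Why: IBX oxidation gives the α-branched aldehyde without epimerisation and the stabilised ylide traps it in the same pot in an E-selective Wittig olefination, so the volatile, epimerisable aldehyde is never handled and the primary amide needed for the C–N coupling is obtained directly.

Step 4
Reactants: 8 5-(4-hydroxyphenyl)pentanoic acid
Product: 10 5-(1-hydroxy-4-oxocyclohexa-2,5-dien-1-yl)pentanoic acid, via hydroperoxide 9 (not isolated)
Conditions: Oxone (8 equiv), KHCO3, MeCN–H2O, rt; then aq. Na2S2O3, rt; acidify to pH 3
Reagents that add atoms: Oxone (potassium peroxymonosulfate, source of singlet oxygen) OOS(=O)(=O)[O-].[K+]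
Why: Base-induced decomposition of peroxymonosulfate gives singlet oxygen, which adds to the para position of the phenolate to give the p-peroxyquinol that thiosulfate reduces to the p-quinol (oxidative dearomatisation); the product is achiral, so no stereocentre is at stake yet.

Step 5
Reactants: 10 5-(1-hydroxy-4-oxocyclohexa-2,5-dien-1-yl)pentanoic acid
Product: 13 5-[(1R,6S)-1,6-dihydroxy-4-oxocyclohex-2-en-1-yl]pentanoic acid, via boronic hemiester 11 (not isolated), via cyclic boronate 12 (not isolated)
Conditions: PhB(OH)2 (1.5 equiv), 9-amino-9-deoxy-epi-quinine or 9-amino-9-deoxy-epi-quinidine (20 mol%, pseudoenantiomer chosen for the 1R,6S configuration of 13), 1,4-dioxane, 30 °C; then pinacol (3 equiv), rt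
Reagents that add atoms: phenylboronic acid OB(O)c1ccccc1
Why: Proposed new method: amine-catalysed, boron-tethered desymmetrising oxa-Michael addition, a formal enantioselective syn-hydration of a p-quinol. The tertiary OH of 10 is reversibly esterified by PhB(OH)2 (11) and the primary amine of the catalyst condenses with the dienone to a cross-conjugated iminium ion, with the substrate's own CO2H serving as the acid co-catalyst so that no ester protection is needed. The quinuclidine nitrogen, held beside one of the two enantiotopic β-carbons, binds the B–OH and delivers its oxygen to that carbon only (5-exo), on the face of the tether. The new C6–O bond is therefore cis to C1–O, and the choice of ring alkene fixes both stereocentres as (1R,6S) at once. Iminium hydrolysis releases boronate 12, a thermodynamic sink that blocks retro-addition and racemisation, and pinacol frees the diol. The closest known reactions are the amine/boronic acid "chiral hydroxide" oxa-Michael addition to acyclic γ-hydroxy enones, primary-amine iminium-catalysed oxa-Michael desymmetrisation of cyclohexadienones carrying carbon-tethered alcohols, and quinuclidinium-guided H2O2 delivery in amine-catalysed enone epoxidation. The sense of induction is set by the catalyst pseudoenantiomer and must be confirmed on the first run.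

Step 6
Reactants: 13 5-[(1R,6S)-1,6-dihydroxy-4-oxocyclohex-2-en-1-yl]pentanoic acid
Product: 14 5-[(1R,6S)-1,6-dihydroxy-3-iodo-4-oxocyclohex-2-en-1-yl]pentanoic acid
Conditions: I2 (2 equiv), pyridine–CH2Cl2 (1:1), 0 °C→rt; aq. Na2S2O3, citric acid
Reagents that add atoms: iodine II
Why: Johnson α-iodination (pyridine conjugate addition, iodination of the enolate, E1cB loss of pyridine) can only occur at the single remaining enone α-C–H, is known for 4,4-disubstituted cyclohexenones, and leaves the diol, the acid and both stereocentres untouched.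

Step 7
Reactants: 14 5-[(1R,6S)-1,6-dihydroxy-3-iodo-4-oxocyclohex-2-en-1-yl]pentanoic acid; 7 (2E,4S,6S)-4,6,8-trimethylnon-2-enamide
Product: 15 Salternamide E, 5-[(1R,6S)-1,6-dihydroxy-4-oxo-3-{[(2E,4S,6S)-4,6,8-trimethylnon-2-enoyl]amino}cyclohex-2-en-1-yl]pentanoic acid
Conditions: CuI (20 mol%), trans-N,N'-dimethylcyclohexane-1,2-diamine (40 mol%), Cs2CO3 (3 equiv), 7 (1.2 equiv), 1,4-dioxane, 50 °C; then aq. NaH2PO4 (pH 4)
Reagents that add atoms: none
Why: Buchwald–Goldberg Cu(I)/diamine vinylic amidation couples the activated α-iodoenone with the primary amide to form the enamide C–N bond at the iodine-bearing carbon, and the mild carbonate base at 50 °C is chosen to spare the β-hydroxy ketone; no stereocentre is involved.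

**Compound list**
1 | 4-methylpent-1-ene | CC(C)CC=C | starting material
2 | [(2S)-2,4-dimethylpentyl]dimethylalumane | CC(C)C[C@H](C)C[Al](C)C | intermediate
3 | (4S)-4,6-dimethylhept-1-ene | CC(C)C[C@H](C)CC=C | intermediate
4 | dimethyl[(2S,4S)-2,4,6-trimethylheptyl]alumane | CC(C)C[C@H](C)C[C@H](C)C[Al](C)C | intermediate
5 | (2S,4S)-2,4,6-trimethylheptan-1-ol | CC(C)C[C@H](C)C[C@H](C)CO | intermediate
6 | (2S,4S)-2,4,6-trimethylheptanal | CC(C)C[C@H](C)C[C@H](C)C=O | intermediate
7 | (2E,4S,6S)-4,6,8-trimethylnon-2-enamide | CC(C)C[C@H](C)C[C@H](C)/C=C/C(N)=O | intermediate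
8 | 5-(4-hydroxyphenyl)pentanoic acid | OC(=O)CCCCc1ccc(O)cc1 | starting material
9 | 5-(1-hydroperoxy-4-oxocyclohexa-2,5-dien-1-yl)pentanoic acid | OOC1(CCCCC(=O)O)C=CC(=O)C=C1 | intermediate
10 | 5-(1-hydroxy-4-oxocyclohexa-2,5-dien-1-yl)pentanoic acid | OC1(CCCCC(=O)O)C=CC(=O)C=C1 | intermediate
11 | 5-(1-{[hydroxy(phenyl)boranyl]oxy}-4-oxocyclohexa-2,5-dien-1-yl)pentanoic acid (boronic hemiester of 10) | OB(OC1(CCCCC(=O)O)C=CC(=O)C=C1)c1ccccc1 | intermediate
12 | 5-[(3aR,7aS)-6-oxo-2-phenyl-6,7-dihydro-1,3,2-benzodioxaborol-3a(7aH)-yl]pentanoic acid (cis-fused cyclic phenylboronate of 13) | C1=C[C@](O2)(CCCCC(=O)O)[C@@H](OB2c3ccccc3)CC1=O | intermediate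
13 | 5-[(1R,6S)-1,6-dihydroxy-4-oxocyclohex-2-en-1-yl]pentanoic acid | O=C1C=C[C@](O)(CCCCC(=O)O)[C@@H](O)C1 | intermediate
14 | 5-[(1R,6S)-1,6-dihydroxy-3-iodo-4-oxocyclohex-2-en-1-yl]pentanoic acid | O=C1C(I)=C[C@](O)(CCCCC(=O)O)[C@@H](O)C1 | intermediate
15 | Salternamide E | CC(C)C[C@H](C)C[C@H](C)/C=C/C(=O)NC1=C[C@](O)(CCCCC(=O)O)[C@@H](O)CC1=O | target

**Step count and risks**

Total step count: 7. Longest linear sequence: 4 (steps 4–7, or steps 1–3 then 7).

Three steps most likely to fail:

Step 5 (the proposed new desymmetrising hydration). The risks are low rate of B–OH delivery, low enantioselectivity, and a racemic background reaction. The fallback uses the known chiral-phosphoric-acid acetalisation/oxa-Michael cascade of p-quinols. It sets out from 10: treatment with 2-methylpropanal and a TRIP-type BINOL phosphoric acid (10 mol%) in toluene gives the cis-fused isobutylidene acetal F1, with the hemiacetal oxygen playing the role of the tethered hydroxide and the acid catalyst choosing the ring alkene. Hydrolysis of the acetal with TFA–H2O (0 °C→rt) then releases the diol, and the route is rejoined at 13. The reported enantioselectivities for p-quinols in this cascade are moderate to good, so a recrystallisation of 13 or 14 may be needed.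

Step 7 (Cu amidation on the unprotected diol acid). The risks are base-induced loss of the β-hydroxyl or retro-aldol opening, and copper sequestration by the carboxylate and diol. The fallback is a protecting-group detour that sets out from 14: 2-methoxypropene and PPTS in CH2Cl2 at 0 °C give the acetonide iodide F2 (any mixed ester on the acid falls off on aqueous work-up). The same CuI/diamine/Cs2CO3 coupling with 7 gives the acetonide amide F3, in which the β-oxygen is tied into a ring so that any elimination is reversible. 80% aq. AcOH at rt to 40 °C removes the acetonide and the route is rejoined at 15.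

Step 2 (second ZACA). The risks are only about 75–80% ee per carboalumination and a difficult syn/anti separation. The fallback replaces carbometalation/oxidation by hydroformylation and sets out from 3: Rh(acac)(CO)2 with the BOBPHOS enantiomer that gives the 2S centre, under CO/H2 (1:1, 5 bar) in toluene at 30–40 °C, performs a branched-selective asymmetric hydroformylation. This gives aldehyde 6 directly (branched:linear about 3:1, linear isomer removed after the olefination). The route is rejoined at 6, which goes straight into the Wittig half of step 3; no new compound is made.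

**Further compounds**
F1 | step 5 | 5-[(2R,3aR,7aS)-6-oxo-2-(propan-2-yl)-6,7-dihydro-1,3-benzodioxol-3a(7aH)-yl]pentanoic acid | O=C1C=C[C@](O2)(CCCCC(=O)O)[C@@H](O[C@H]2C(C)C)C1
F2 | step 7 | 5-[(3aR,7aS)-5-iodo-2,2-dimethyl-6-oxo-6,7-dihydro-1,3-benzodioxol-3a(7aH)-yl]pentanoic acid | O=C1C(I)=C[C@](O2)(CCCCC(=O)O)[C@@H](OC2(C)C)C1
F3 | step 7 | 5-[(3aR,7aS)-2,2-dimethyl-6-oxo-5-{[(2E,4S,6S)-4,6,8-trimethylnon-2-enoyl]amino}-6,7-dihydro-1,3-benzodioxol-3a(7aH)-yl]pentanoic acid | CC(C)C[C@H](C)C[C@H](C)/C=C/C(=O)NC1=C[C@](O2)(CCCCC(=O)O)[C@@H](OC2(C)C)CC1=O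
F0 | step 2 | none | none
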